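The data stem from a simulated flask on assumed constants, and the scatter is random.

| flask | Z | G | remark | time |
|---|---|---|---|---|
| green | 1 M | 15 mol% | run made earlier |  |
| amber | 0.50 M | 15 mol% | run made earlier |  |
| blue | 2 M | 15 mol% | run made earlier |  |
| violet | 1 M | 22 mol% | run made earlier |  |
| beta | 1.0 M | 15 mol% | a closed flask charged with all of it at once and left for 4.0 h | 4.0 h |
| theta | 1.0 M | 15 mol% | a single well-mixed tank run continuously and read at steady state, 20.0 h in it on average |  |
| alpha | 1.0 M | 15 mol% | a single well-mixed tank run continuously and read at steady state, 4.0 h in it on average |  |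
| delta | 1.0 M (fed, over 4.00 h) | 15 mol% | a stirred flask in which Z is dosed at a steady rate over 4.00 h without added volume, worked up at 4.0 h | 4.0 h |

| run | time / h | L / % | Z / % |
|---|---|---|---|
| green | 0.333 | 5.2 | 20.0 |
| green | 0.833 | 6.8 | 7.7 |
| green | 1.50 | 9.0 | 3.4 |
| green | 2.50 | 10.3 | 1.4 |
| amber | 0.417 | 3.6 | 27.2 |
| amber | 1.00 | 6.6 | 15.5 |
| amber | 2.00 | 7.8 | 8.2 |
| amber | 3.00 | 11.0 | 3.6 |
| blue | 0.417 | 6.8 | 8.3 |
| blue | 1.00 | 8.5 | 2.9 |
| blue | 2.00 | 10.8 | 0 |
| blue | 3.00 | 9.6 | 1.1 |
| violet | 0.833 | 10.7 | 7.4 |
| violet | 1.50 | 11.4 | 2.9 |
| violet | 2.50 | 13.9 | 1.9 |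
| violet | 3.00 | 14.0 | 2.6 |

(scatter of a reading: 1 percentage point)

- the stated concentrations are those of everything mixed, before any reaction; amounts are the same in each set-up
- the feed brings no volume worth counting
- the earlier runs were made in a closed, stirred flask
- a reading or a percentage of L counts all its forms, free or not
- a reading of Z is of its free form alone

- the set-up with the highest amount of L at the outlet or at the end, in percent of the Z put in ("none" if the first two lie within 2 percentage points) (beta / theta / alpha / delta / none)
- amount of L at the outlet or at the end, in percent of the Z put in, beta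
- amount of L at the outlet or at the end, in percent of the Z put in, theta
- amount of L at the outlet or at the end, in percent of the Z put in, alpha
- amount of L at the outlet or at the end, in percent of the Z put in, delta

Read the green run at 0.333 h: Z is down to 20.0% of the charge, yet L stands at 5.2%. Where did the rest go? The last two green readings show a pseudo-first-order fall, a = 0.887 h⁻¹, but at that rate the green run would still hold 74.4% at its first reading, more than was read. So I take a second loss, going with the square of the standing fraction z, and read its rate from that first reading: w = 12.0 h⁻¹, at this charge and loading.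

Which loss wins? Divide one rate by the other and time drops out: b = a/w = 7.39% is the break-even fraction, the standing z at which both losses run equally. Of whatever Z is lost at z, the first-order path takes b/(b+z), the selectivity at that z.

How much of that path ends as L? Reckoned from the full charge down to z of zero, the path takes 19.8% of the charge, and the last green L reading, taken with 1.4% of Z still read, is f = 0.521 of that.

So you want z low. My balances put the standing z of theta at 3.64%, of alpha at 10.4%, and of delta, where loss keeps pace with the feed, at 11.2%. Theta holds the lowest. I reckon L at 33.6% for theta and 19.3% for alpha.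

The forecast names theta, with 10.8% for beta, 33% for theta, 19% for alpha and 18.5% for delta, on the ground that “Low standing Z therefore favours L”.

The flask gives theta: 10.8% for beta, 34.6% for theta, 17.2% for alpha, 16.6% for delta.

    Z + G → Q (k = 6.90 × 10⁻⁴ M⁻¹ s⁻¹)
    Q → G + L (k = 0.00454 s⁻¹)
    Z + L ⇌ J, settled at all times (K = 14.2 M⁻¹)
    2 Z → E (k = 0.00147 M⁻¹ s⁻¹)

Put the Z of alpha at the outlet, 11.9%, into the carried share, and f gives 17.6% of L against the 17.2% that alpha gives. Has beta come to rest at 4.0 h? No. Its free Z is 1.54%, below b, and the same rule turns that into 0.664% of L. Yet left ten times as long, beta gains 3.0 percentage points, more than its free Z, a figure that leaves out the Z held in J. Beta stands at 13.8% of L, J counted in, after 40.0 h.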